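**Analysis of the target**

The target joins two C15 halves at the spiro carbon C12. The upper half is a guaianolide-type tricycle: an α-methylene γ-lactone (C2, C3, O5, C6, C38) trans-fused to a seven-membered ring (C6–C7–C8–C10–C36–C37–C38) that shares C10 and C36 with a norbornene (C10, C11, C12, C33, C34=C36, bridge C39). The lower half is a cyclohexene (C16, C17, C18, C21=C31, C32) whose γ-lactone (C12, C13, O15, C16, C32) is spiro at C12 and cis-fused at C16/C32. There are eleven stereocentres: C6 R, C8 R, C10 R, C12 R, C16 S, C18 R, C22 R, C32 S, C33 S, C38 S, C39 R. On the norbornene the C39 acetate points to the C11–C12 bridge (anti to the C34=C36 alkene), C13 is endo and C32 exo; on the seven-membered ring H6 and H38 are trans and the C8 methyl lies on the face opposite to C11. In the cyclohexene O15, C12 and the C18 hydroxyl share one face. Sensitive groups are the exocyclic methylene lactone (Michael acceptor), two acetates, a 7-norbornenyl acetate anti to an alkene (ionisable), and, one stage earlier, a tertiary β-hydroxy aldehyde (retro-aldol, dehydration). The synthesis is hard because the quaternary centres C10 (bridgehead) and C12 (spiro) sit at the junction and all stereochemical information between the halves must pass through C12. The strategy rests on the homoallylic array O15–C16–C32–C31=C21: an aldehyde at C16 adding to C32 of a C31=C32 alkene, with the C21 hydrogen moving to oxygen, closes the cyclohexene and sets C16 and C32. Because C12 is quaternary, C21–H is the only allylic hydrogen that can be transferred.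

**Retrosynthetic reasoning**

52 ⇒ 51. The C13–O15 bond of the lower lactone is cut first. A cis γ-hydroxy methyl ester lactonises readily, so the last step only has to bring O15 onto the endo ester.

51 ⇒ 50. The C16–C32 bond is cut as a carbonyl-ene reaction, restoring the (E)-C31=C32 alkene and the hydrogen on C21. This is the only cut that removes a ring and two stereocentres (C16, C32) at once while leaving a precursor in which C18 and C21 can direct the outcome. In the usual classification by where the tether joins the ene unit it is the type 3 mode (tether on the hydrogen-donating allylic carbon), not the type 1 mode. The forward step needs an aluminium Lewis acid that chelates the C18 alkoxide and the C16 carbonyl.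

50 ⇒ 49 ⇒ 44 ⇒ 27 + 43. The C31=C32 alkene is cut as a Julia–Kocienski olefination. The aldehyde is put on the norbornene (C32, non-enolisable) and the sulfone on the chain (C31), so that no neopentyl sulfone has to be made and the C21 centre is never α to a carbonyl. Three groups are masked through this basic step and released afterwards: C16 as a dioxolane, C13 as a silyloxymethyl group (oxidised to the ester in 45–49), and the methylene lactone as its dimethylamine adduct (released by methylation in 47 → 49).

27 ⇒ 26 + 24. The norbornene is cut at C10–C11 and C12–C33 as a Diels–Alder reaction of acetoxy diene 26 with enal 24. A 2-substituted acrolein is chosen because its formyl group goes exo (C32) and the other substituent endo (C13). The diene's acetoxy group directs the dienophile to its own face, which is also the face away from the C8 methyl. Bonding of the dienophile CH2 to the fully substituted C10 avoids two adjacent quaternary carbons.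

26 ⇒ 21 ⇒ 18. The labile diene is made only at the moment of use, by selenoxide elimination across C33–C34 of 21. The C39 oxygen comes from reduction of enone 18 under catalyst control, and the selenium from its α′ position.

18 ⇒ 17 ⇒ 15. The five-membered ring is cut at C34–C36 as a Nazarov cyclisation of dienone 17, made from aldehyde 15 and a propenyl nucleophile. C34 is formed as a mixture, which does not matter because it becomes sp2 in 26.

15 ⇒ 14 ⇒ 11. The seven-membered ring is cut at its only alkene, C10=C36, by ring-closing metathesis. The methylene on C10 comes from α-methylenation of aldehyde 13.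

11 ⇒ 9 ⇒ 6 ⇒ 1. The trans lactone is cut at C38–C37 (conjugate addition of an allyl group to butenolide 9, anti to the C6 side chain) and at C2–C1 (Mannich trapping of the enolate). C6 comes from asymmetric reduction of ynone 6. C8 is bought with hemiester 1, whose two ends are told apart by reducing the ester and not the acid.

43 ⇒ 36 ⇒ 35 ⇒ 32 ⇒ 28 + 29. The tertiary carbinol C18 is cut at C18–C19: a methyl nucleophile adds to ketone 35 under chelation by the C31 benzyloxy group, anti to the C22 branch. C21 is set by auxiliary-controlled alkylation of imide 31. C22 comes from acid 28. The alkene of 28 serves as the latent C26 acetate.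

**Alternatives that were turned down**

Alternative 1: The seven-membered ring is cut at C7–C8 and C37–C38. Forward, an oxyallyl cation adds in a (4+3) sense across an exocyclic diene on a cyclopentane ketal and gives hydroazulenone A1 (C10=C36 alkene, C6 ketone, C8 methyl, C38 acetate arm).
- For: one step builds the upper bicycle with its ketone handle and side chain. This is shorter than the metathesis/Nazarov sequence used here (steps 10–14), and on step economy for that part it is stronger.
- Against: both partners are unsymmetrical, so orientation is not fixed. The three centres C8, C38 and C34 arise through a stepwise-prone cation with compact and extended transition states close in energy. The hard part of the target (C10, C12 and the whole lower half) is untouched.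
- Comparison: the chosen strategy spends more steps on the bicycle but sets C6, C8 and C38 by reagent or chiral-pool control, and uses its key step where the molecule is hardest, closing the last carbocycle under control of existing centres.

Alternative 2: The norbornene is cut at C12–C33. Forward, the silyl ketene acetal of a δ-lactone, acylated on a tertiary oxygen at C36, undergoes an Ireland–Claisen ring contraction to the endo acid A2.
- For: the rearrangement is intramolecular, so the C10/C12 regiochemistry that the intermolecular cycloaddition must win by sterics is not in question. On that point it is stronger.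
- Against: it needs a lactone on a hindered tertiary allylic oxygen and enolisation at a carbon that already carries the complete lower ring. The contraction must pass a boat-like array to form a strained bicycle. Five silyl groups have to be removed and replaced by two acetates and a methylene lactone afterwards. The route is linear, because the lower ring must be complete before the upper half is built on it.
- Comparison: the chosen route is convergent and fixes C12 in one bimolecular step on a rigid diene, at the price of a regiochemical risk that is named below.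

Alternative 3: The seven-membered ring and upper lactone are cut at C6–C38. Forward, an allylchromium species made with CrCl2 from a bromomethyl enoate arm on C36 adds to the C6 aldehyde and gives hydroxy ester A3, which lactonises.
- For: divalent chromium is chemoselective for aldehydes. Anti addition gives the trans lactone, and the methylene lactone appears only at the end, so it needs no masking. On that point it is stronger.
- Against: it closes a seven-membered ring last, onto a neopentyl arm at bridgehead C10, with C6 and C38 to be set relative to distant centres and no chelate to help. A reactive allylic bromide must be installed on the complete dimer.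
- Comparison: the chosen key step closes a six-membered ring through a chelate, and the seven-membered ring is made early by metathesis, where failure costs little. The methylene lactone problem is solved by amine masking at no extra step.

Key step: step 38

Assumption: C34 (and C33 in 19–21 and 25) are carried as epimer mixtures and the Grignard reagent of step 12 as its E/Z mixture; all converge when C33 and C34 become sp2 in diene 26.

**Steps**

Step 1
Reactants: 1 methyl hydrogen (R)-3-methylglutarate
Product: 3 (S)-4-methyloxan-2-one, via hydroxy acid 2 (not isolated)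
Conditions: LiBH4, THF, 0 °C → reflux; then 2 M HCl, 20 °C
Reagents that add atoms: none
Why: LiBH4 reduces the ester but not the lithium carboxylate (chemoselective hydride reduction), and acid closes the δ-lactone; C8 is bought with 1 and is never next to an acidic position.

Step 2
Reactants: 3 lactone
Product: 4 (S)-5-hydroxy-N-methoxy-N,3-dimethylpentanamide
Conditions: MeNH(OMe)·HCl, i-PrMgCl, THF, −20 → 0 °C
Reagents that add atoms: N,O-dimethylhydroxylamine hydrochloride, CNOC.Cl
Why: Weinreb aminolysis of the lactone by the magnesium amide; this turns the former acid end into the acylating end (C6) and frees the C39 hydroxyl.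

Step 3
Reactants: 4 hydroxy amide
Product: 5 TBS ether of 4
Conditions: TBSCl, imidazole, DMF, 20 °C
Reagents that add atoms: tert-butyldimethylsilyl chloride, CC(C)(C)[Si](C)(C)Cl
Why: Standard silylation of the primary alcohol, so that the acetylide of step 4 meets no acidic proton.

Step 4
Reactants: 5 Weinreb amide
Product: 6 ynone
Conditions: methyl propiolate, LiHMDS, THF, −78 °C; then 5, −78 → −40 °C
Reagents that add atoms: methyl propiolate, C#CC(=O)OC
Why: Acylation of the lithium acetylide by the Weinreb amide; the chelated tetrahedral intermediate stops at the ketone.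

Step 5
Reactants: 6 ynone
Product: 7 (R)-propargylic alcohol
Conditions: RuCl[(R,R)-TsDPEN](p-cymene) (2 mol%), i-PrOH, 20 °C
Reagents that add atoms: none
Why: Noyori asymmetric transfer hydrogenation of an alkynyl ketone; with the alkyne as the π-directing group the (R,R) catalyst gives the (R)-carbinol, which sets C6 independently of C8.

Step 6
Reactants: 7 propargylic alcohol
Product: 9 butenolide, via Z-enoate 8 (not isolated)
Conditions: H2 (1 atm), Pd/CaCO3 (Pb-poisoned), quinoline, EtOAc; then CSA (cat.), CH2Cl2, 20 °C
Reagents that add atoms: none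
Why: Lindlar semihydrogenation gives the (Z)-γ-hydroxy enoate, which lactonises under acid; C6 is not touched.

Step 7
Reactants: 9 butenolide
Product: 11 amino lactone, via silyl ketene acetal 10 (not isolated)
Conditions: allylMgBr, CuBr·SMe2 (10 mol%), TMSCl, THF, −78 °C; then CH2=NMe2+ I−, CH2Cl2, −78 → 20 °C
Reagents that add atoms: allylmagnesium bromide, C=CC[Mg]Br; dimethylmethyleneiminium iodide, C=[N+](C)C.[I-]
Why: Copper-catalysed, TMSCl-assisted conjugate addition puts the allyl group anti to the C6 side chain (sets C38, trans lactone). The silyl ketene acetal then undergoes a Mannich reaction anti to the allyl group; this C2 centre is erased later, and the amine masks the methylene lactone.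

Step 8
Reactants: 11 silyl ether
Product: 12 primary alcohol
Conditions: HF·pyridine, THF, 0 → 20 °C
Reagents that add atoms: none
Why: Fluoride cleavage of the primary TBS ether; the amine is protonated and inert.

Step 9
Reactants: 12 alcohol
Product: 13 aldehyde
Conditions: Dess–Martin periodinane, NaHCO3, CH2Cl2, 0 °C
Reagents that add atoms: none
Why: Dess–Martin oxidation of a primary alcohol; the α-carbon (C10) is a methylene, so nothing can epimerise.

Step 10
Reactants: 13 aldehyde
Product: 14 2-substituted acrolein
Conditions: 37% aq. HCHO, pyrrolidine (10 mol%), EtCO2H (10 mol%), i-PrOH, 45 °C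
Reagents that add atoms: formaldehyde, C=O
Why: Amine-catalysed α-methylenation of an aldehyde (Mannich condensation, then elimination); only the enolisable aldehyde reacts, and C8 is not acidic under these conditions.

Step 11
Reactants: 14 diene
Product: 15 cycloheptenecarbaldehyde
Conditions: second-generation Hoveyda–Grubbs catalyst (5 mol%), CSA (1.1 equiv), toluene, 80 °C; NaHCO3 work-up
Reagents that add atoms: none
Why: Ring-closing metathesis between the 1,1-disubstituted enal alkene and the allyl terminus gives the trisubstituted C10=C36 alkene with loss of ethene. The trans lactone holds the two arms together, and CSA protonates the amine so that it does not bind ruthenium.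

Step 12
Reactants: 15 enal
Product: 16 dienol (C39 epimers)
Conditions: prop-1-enylmagnesium bromide, THF, −78 °C
Reagents that add atoms: prop-1-enylmagnesium bromide, CC=C[Mg]Br
Why: Grignard 1,2-addition to the aldehyde is much faster than attack on the lactone at −78 °C; the carbinol centre is oxidised next, so its configuration does not matter.

Step 13
Reactants: 16 dienol
Product: 17 cross-conjugated dienone
Conditions: MnO2, CH2Cl2, 20 °C
Reagents that add atoms: none
Why: MnO2 oxidises the doubly allylic alcohol selectively.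

Step 14
Reactants: 17 dienone
Product: 18 tricyclic enone (C34 epimers)
Conditions: TfOH (2.5 equiv), CH2Cl2, 0 → 20 °C
Reagents that add atoms: none
Why: Nazarov cyclisation: the protonated dienone closes by conrotatory 4π electrocyclisation to form C34–C36, and loss of the C36 proton places the alkene at the ring fusion (C10=C36, the more substituted enone). C34 forms as a mixture that converges in step 20.

Step 15
Reactants: 18 enone
Product: 19 α′-phenylselenide
Conditions: LDA, THF, −78 °C; PhSeBr
Reagents that add atoms: phenylselenyl bromide, Br[Se]c1ccccc1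
Why: Kinetic deprotonation at the only α′ methylene (C33), then selenenylation anti to the C34 methyl; this puts selenium syn to the C34 hydrogen needed for step 20.

Step 16
Reactants: 19 selenide
Product: 20 C39 alcohol
Conditions: (S)-2-methyl-CBS-oxazaborolidine (0.5 equiv), catecholborane, toluene, −78 °C
Reagents that add atoms: none
Why: CBS reduction under catalyst control, with the α-substituted enone carbon C10 as the large group, sets C39 with oxygen on the face opposite to the C8 methyl; catecholborane tolerates the selenide and the amine.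

Step 17
Reactants: 20 alcohol
Product: 21 allylic acetate
Conditions: Ac2O, Et3N, DMAP (cat.), CH2Cl2, 0 °C
Reagents that add atoms: acetic anhydride, CC(=O)OC(C)=O
Why: Acylation of the secondary alcohol; the acetate is both the target's C39 group and the face-directing group for step 20.

Step 18
Reactants: 22 2-methylidenepropane-1,3-diol
Product: 23 mono-TBS ether
Conditions: NaH (1.0 equiv), TBSCl (1.0 equiv), THF, 0 °C
Reagents that add atoms: tert-butyldimethylsilyl chloride, CC(C)(C)[Si](C)(C)Cl
Why: Monosilylation of a symmetrical diol through its monosodium alkoxide.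

Step 19
Reactants: 23 allylic alcohol
Product: 24 2-(silyloxymethyl)acrolein
Conditions: MnO2, CH2Cl2, 20 °C
Reagents that add atoms: none
Why: MnO2 oxidation of an allylic alcohol to the enal.

Step 20
Reactants: 21 seleno acetate; 24 enal
Product: 27 norbornene aldehyde, via selenoxide 25 (not isolated), via diene 26 (not isolated)
Conditions: 30% H2O2, pyridine, CH2Cl2, 0 °C; cold aqueous wash; then 24 (3 equiv), BHT, toluene (2 M), 0 → 20 °C
Reagents that add atoms: none
Why: Selenoxide syn-elimination towards the C34 hydrogen (elimination towards the acetoxy-bearing carbon is disfavoured) gives 5-acetoxycyclopentadiene 26, which is trapped at once in a thermal Diels–Alder reaction. The dienophile adds on the face syn to the acetoxy group (the known preference of 5-acyloxycyclopentadienes, here also the face away from the C8 methyl). Its CH2 bonds to the fully substituted C10 and its formyl group goes exo (as for 2-substituted acroleins), which sets C10, C12 and C33.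

Step 21
Reactants: 28 (R)-citronellic acid; 29 (S)-4-benzyloxazolidin-2-one
Product: 31 N-acyl oxazolidinone, via mixed anhydride 30 (not isolated)
Conditions: PivCl, Et3N, THF, −20 °C; then 29, LiCl, −20 → 20 °C
Reagents that add atoms: none
Why: N-Acylation of the oxazolidinone by the mixed pivalic anhydride; C22 comes from 28.

Step 22
Reactants: 31 imide
Product: 32 α-benzyloxymethyl imide
Conditions: TiCl4, i-Pr2NEt, CH2Cl2, 0 °C; BnOCH2Cl
Reagents that add atoms: benzyl chloromethyl ether, ClCOCc1ccccc1
Why: Evans alkylation: the chelated (Z)-titanium enolate is attacked on the face opposite to the benzyl group, which sets C21 (R) whatever the C22 centre prefers.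

Step 23
Reactants: 32 imide
Product: 33 carboxylic acid
Conditions: LiOH, 30% H2O2, THF–H2O, 0 °C; Na2SO3
Reagents that add atoms: hydrogen peroxide (as LiOOH), OO
Why: Hydroperoxide attacks the exocyclic carbonyl selectively and does not epimerise C21; the auxiliary is recovered.

Step 24
Reactants: 33 acid
Product: 35 keto acetal, via acid chloride 34 (not isolated)
Conditions: 1-chloro-N,N,2-trimethylprop-1-en-1-amine, CH2Cl2, 0 °C; then (1,3-dioxolan-2-ylmethyl)magnesium bromide, CuI (10 mol%), THF, −78 °C
Reagents that add atoms: (1,3-dioxolan-2-ylmethyl)magnesium bromide, Br[Mg]CC1OCCO1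
Why: Neutral acid chloride formation (no HCl, so the trisubstituted alkene is safe), then copper-catalysed acylation of the commercial acetal Grignard reagent, which stops at the hindered ketone.

Step 25
Reactants: 35 ketone
Product: 36 tertiary alcohol
Conditions: MeMgBr, Et2O–CH2Cl2, −78 → −20 °C
Reagents that add atoms: methylmagnesium bromide, C[Mg]Br
Why: Chelation-controlled Grignard addition: magnesium bridges the ketone and the benzyloxy oxygen, and methyl enters anti to the branched C22 substituent (the Felkin–Anh model predicts the same face). This gives (R)-C18.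

Step 26
Reactants: 36 alkene
Product: 38 diol, via aldehyde 37 (not isolated)
Conditions: O3, CH2Cl2–MeOH, −78 °C; Me2S; then NaBH4, 0 °C
Reagents that add atoms: ozone, [O-][O+]=O
Why: Ozonolysis of the only alkene present, then reduction to the C26 alcohol.

Step 27
Reactants: 38 diol
Product: 39 primary acetate
Conditions: Ac2O, pyridine, CH2Cl2, 0 °C
Reagents that add atoms: acetic anhydride, CC(=O)OC(C)=O
Why: Selective acetylation of the primary alcohol; the tertiary alcohol does not react without DMAP.

Step 28
Reactants: 39 benzyl ether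
Product: 40 primary alcohol
Conditions: H2 (1 atm), Pd/C, EtOAc, 20 °C
Reagents that add atoms: none
Why: Hydrogenolysis of the benzyl ether; no alkene is present.

Step 29
Reactants: 40 alcohol
Product: 41 tetrazolyl sulfide
Conditions: 1-phenyl-1H-tetrazole-5-thiol, PPh3, DIAD, THF, 0 → 20 °C
Reagents that add atoms: 1-phenyl-1H-tetrazole-5-thiol, Sc1nnnn1-c1ccccc1
Why: Mitsunobu thioetherification of the primary alcohol; the tertiary alcohol is inert.

Step 30
Reactants: 41 sulfide
Product: 42 sulfone
Conditions: (NH4)6Mo7O24·4H2O (cat.), 30% H2O2, EtOH, 0 → 20 °C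
Reagents that add atoms: hydrogen peroxide, OO
Why: Molybdate-catalysed oxidation of sulfide to sulfone.

Step 31
Reactants: 42 hydroxy sulfone
Product: 43 TES ether
Conditions: TESOTf, 2,6-lutidine, CH2Cl2, −78 → 0 °C
Reagents that add atoms: triethylsilyl trifluoromethanesulfonate, CC[Si](CC)(CC)OS(=O)(=O)C(F)(F)F
Why: Silylation of the tertiary alcohol, so that no alkoxide can attack the tetrazolyl sulfone (Smiles-type ipso substitution) or an acetate in step 32.

Step 32
Reactants: 27 aldehyde; 43 sulfone
Product: 44 (E)-alkene
Conditions: 43, KHMDS, DME, −60 °C; then 27, −60 → 20 °C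
Reagents that add atoms: none
Why: Julia–Kocienski olefination: the potassium sulfonyl anion adds to the non-enolisable aldehyde, and Smiles rearrangement with loss of SO2 and the tetrazolone gives the alkene. Phenyltetrazolyl sulfones with branched partners give the E isomer, and the masked lactone offers no Michael acceptor.

Step 33
Reactants: 44 bis-silyl ether
Product: 45 diol
Conditions: HF·pyridine, pyridine, THF, 0 → 20 °C
Reagents that add atoms: none
Why: Buffered fluoride removes the primary TBS and tertiary TES ethers; acetates and dioxolane survive.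

Step 34
Reactants: 45 diol
Product: 46 C13 aldehyde
Conditions: Dess–Martin periodinane, NaHCO3, CH2Cl2, 0 → 20 °C
Reagents that add atoms: none
Why: Dess–Martin oxidation of the neopentyl primary alcohol; the tertiary alcohol cannot be oxidised.

Step 35
Reactants: 46 aldehyde
Product: 47 C13 carboxylic acid
Conditions: NaClO2, NaH2PO4, 2-methylbut-2-ene, t-BuOH–H2O, 20 °C
Reagents that add atoms: sodium chlorite, [Na+].[O-]Cl=O
Why: Pinnick oxidation of a non-enolisable aldehyde; the scavenger protects the alkenes and the protonated amine is not oxidised.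

Step 36
Reactants: 47 amino acid
Product: 49 methyl ester with free methylene lactone, via ammonium salt 48 (not isolated)
Conditions: MeI (excess), K2CO3, DMF, 20 → 40 °C
Reagents that add atoms: iodomethane, CI
Why: Carboxylate O-methylation and exhaustive N-methylation occur together; the quaternary ammonium salt then undergoes base-induced β-elimination (E1cB) and releases the α-methylene lactone.

Step 37
Reactants: 49 dioxolane
Product: 50 β-hydroxy aldehyde
Conditions: TsOH·H2O (cat.), acetone–H2O, 20 °C
Reagents that add atoms: water, O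
Why: Mild acid-catalysed acetal hydrolysis; short contact avoids dehydration of the β-hydroxy aldehyde and ionisation of the C39 acetate.

Step 38
Reactants: 50 β-hydroxy aldehyde
Product: 51 cyclohexenediol methyl ester
Conditions: Me2AlCl (2.2 equiv), CH2Cl2, −78 → −20 °C; aq. potassium sodium tartrate
Reagents that add atoms: none
Why: Me2AlCl first turns the C18 hydroxyl into an aluminium alkoxide (methane is lost); the aluminium then binds the C16 carbonyl oxygen in a six-membered chelate and activates the aldehyde. C16 bonds to C32 of the E-alkene while the C21 hydrogen passes to the carbonyl oxygen, either in one six-centre step or through a short-lived C31 cation that the alkoxide deprotonates; the alkene ends at C21=C31. The closest known reaction is the Lewis acid-promoted cyclisation of 5-alkenals to cyclohex-3-enols, a type 3 intramolecular carbonyl-ene reaction; it has not been run next to a quaternary carbon. The six-membered ring closes in the 6-endo mode through a boat-like array with O16 and H21 in the two flagpole positions. C16 is set by the chelate, which holds the carbonyl oxygen on the face of the C18 oxygen; C32 is set by the E geometry, which puts C12 pseudo-equatorial and cis to the new hydroxyl. The sense is fixed because the (R)-C21 centre of 50 offers its hydrogen only on the oxygen-bearing face. The step needs proton loss instead of chloride capture or a hydride shift at C31, which the proton-scavenging Me2AlCl favours, and bond formation at C32 instead of C31, which is secured because C12 is quaternary (no second allylic hydrogen, and attack at C31 would leave a neopentyl cation).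

Step 39
Reactants: 51 hydroxy ester
Product: 52 target CNP0257312.1
Conditions: CSA (cat.), CH2Cl2, 20 °C
Reagents that add atoms: none
Why: Acid-catalysed lactonisation of the cis γ-hydroxy ester onto the endo methyl ester closes the spiro lactone; it may already occur on work-up of step 38.

**Compound list**

1 | methyl hydrogen (R)-3-methylglutarate | OC(=O)C[C@@H](C)CC(=O)OC | starting material
2 | (S)-5-hydroxy-3-methylpentanoic acid | OC(=O)C[C@@H](C)CCO | intermediate
3 | (S)-4-methyloxan-2-one | O=C1C[C@@H](C)CCO1 | intermediate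
4 | (S)-5-hydroxy-N-methoxy-N,3-dimethylpentanamide | CON(C)C(=O)C[C@@H](C)CCO | intermediate
5 | (S)-5-[(tert-butyldimethylsilyl)oxy]-N-methoxy-N,3-dimethylpentanamide | CON(C)C(=O)C[C@@H](C)CCO[Si](C)(C)C(C)(C)C | intermediate
6 | methyl (S)-8-[(tert-butyldimethylsilyl)oxy]-6-methyl-4-oxooct-2-ynoate | COC(=O)C#CC(=O)C[C@@H](C)CCO[Si](C)(C)C(C)(C)C | intermediate
7 | methyl (4R,6S)-8-[(tert-butyldimethylsilyl)oxy]-4-hydroxy-6-methyloct-2-ynoate | COC(=O)C#C[C@H](O)C[C@@H](C)CCO[Si](C)(C)C(C)(C)C | intermediate
8 | methyl (2Z,4R,6S)-8-[(tert-butyldimethylsilyl)oxy]-4-hydroxy-6-methyloct-2-enoate | COC(=O)/C=C\[C@H](O)C[C@@H](C)CCO[Si](C)(C)C(C)(C)C | intermediate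
9 | (R)-5-[(S)-4-[(tert-butyldimethylsilyl)oxy]-2-methylbutyl]furan-2(5H)-one | O=C1C=C[C@@H](C[C@@H](C)CCO[Si](C)(C)C(C)(C)C)O1 | intermediate
10 | (4S,5R)-4-allyl-5-[(S)-4-[(tert-butyldimethylsilyl)oxy]-2-methylbutyl]-2-(trimethylsilyloxy)-4,5-dihydrofuran | C[Si](C)(C)OC1=C[C@H](CC=C)[C@@H](C[C@@H](C)CCO[Si](C)(C)C(C)(C)C)O1 | intermediate
11 | (3R,4S,5R)-4-allyl-5-[(S)-4-[(tert-butyldimethylsilyl)oxy]-2-methylbutyl]-3-[(dimethylamino)methyl]oxolan-2-one | CN(C)C[C@@H]1C(=O)O[C@H](C[C@@H](C)CCO[Si](C)(C)C(C)(C)C)[C@H]1CC=C | intermediate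
12 | (3R,4S,5R)-4-allyl-3-[(dimethylamino)methyl]-5-[(S)-4-hydroxy-2-methylbutyl]oxolan-2-one | CN(C)C[C@@H]1C(=O)O[C@H](C[C@@H](C)CCO)[C@H]1CC=C | intermediate
13 | (R)-4-[(2R,3S,4R)-3-allyl-4-[(dimethylamino)methyl]-5-oxooxolan-2-yl]-3-methylbutanal | CN(C)C[C@@H]1C(=O)O[C@H](C[C@@H](C)CC=O)[C@H]1CC=C | intermediate
14 | (R)-4-[(2R,3S,4R)-3-allyl-4-[(dimethylamino)methyl]-5-oxooxolan-2-yl]-3-methyl-2-methylidenebutanal | CN(C)C[C@@H]1C(=O)O[C@H](C[C@@H](C)C(=C)C=O)[C@H]1CC=C | intermediate
15 | (3R,3aS,7R,8aR)-3-[(dimethylamino)methyl]-7-methyl-2-oxo-3,3a,4,7,8,8a-hexahydro-2H-cyclohepta[b]furan-6-carbaldehyde | CN(C)C[C@@H]1C(=O)O[C@@H]2C[C@@H](C)C(C=O)=CC[C@@H]12 | intermediate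
16 | 6-[(E)-1-hydroxybut-2-enyl] analogue of 15 (carbinol epimers at C39) | CN(C)C[C@@H]1C(=O)O[C@@H]2C[C@@H](C)C(C(O)/C=C/C)=CC[C@@H]12 | intermediate
17 | 6-[(E)-but-2-enoyl] analogue of 15 (dienone) | CN(C)C[C@@H]1C(=O)O[C@@H]2C[C@@H](C)C(C(=O)/C=C/C)=CC[C@@H]12 | intermediate
18 | tricyclic enone: lactone-fused hydroazulenone, ketone at C39, alkene C10=C36, methyl at C34 (C34 epimers) | CN(C)C[C@@H]1C(=O)O[C@@H]2C[C@@H](C)C3=C(C[C@@H]12)C(C)CC3=O | intermediate
19 | C33 phenylselenide of 18 (selenium trans to the C34 methyl; C34 epimers) | CN(C)C[C@@H]1C(=O)O[C@@H]2C[C@@H](C)C3=C(C[C@@H]12)C(C)C([Se]c1ccccc1)C3=O | intermediate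
20 | C39 alcohol from 19 (hydroxyl on the face opposite to the C8 methyl) | CN(C)C[C@@H]1C(=O)O[C@@H]2C[C@@H](C)C3=C(C[C@@H]12)C(C)C([Se]c1ccccc1)[C@H]3O | intermediate
21 | C39 acetate of 20 | CN(C)C[C@@H]1C(=O)O[C@@H]2C[C@@H](C)C3=C(C[C@@H]12)C(C)C([Se]c1ccccc1)[C@H]3OC(C)=O | intermediate
22 | 2-methylidenepropane-1,3-diol | C=C(CO)CO | starting material
23 | 2-{[(tert-butyldimethylsilyl)oxy]methyl}prop-2-en-1-ol | C=C(CO)CO[Si](C)(C)C(C)(C)C | intermediate
24 | 2-{[(tert-butyldimethylsilyl)oxy]methyl}prop-2-enal | C=C(C=O)CO[Si](C)(C)C(C)(C)C | intermediate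
25 | selenoxide of 21 | CN(C)C[C@@H]1C(=O)O[C@@H]2C[C@@H](C)C3=C(C[C@@H]12)C(C)C([Se](=O)c1ccccc1)[C@H]3OC(C)=O | intermediate
26 | acetoxy cyclopentadiene: diene C10=C36–C34=C33, acetate on sp3 C39, amine-masked trans lactone | CN(C)C[C@@H]1C(=O)O[C@@H]2C[C@@H](C)C3=C(C[C@@H]12)C(C)=C[C@H]3OC(C)=O | intermediate
27 | norbornene aldehyde: Diels–Alder adduct with C32 formyl exo, C13 silyloxymethyl endo, C39 acetate anti to the C34=C36 alkene, amine-masked lactone | CN(C)C[C@@H]1C(=O)O[C@@H]2C[C@@H](C)[C@]34C[C@](C=O)(CO[Si](C)(C)C(C)(C)C)[C@H](C(C)=C3C[C@@H]12)[C@H]4OC(C)=O | intermediate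
28 | (R)-citronellic acid [(3R)-3,7-dimethyloct-6-enoic acid] | OC(=O)C[C@H](C)CCC=C(C)C | starting material
29 | (S)-4-benzyloxazolidin-2-one | O=C1N[C@@H](Cc2ccccc2)CO1 | starting material
30 | (3R)-3,7-dimethyloct-6-enoic pivalic anhydride | CC(C)(C)C(=O)OC(=O)C[C@H](C)CCC=C(C)C | intermediate
31 | (S)-4-benzyl-3-[(3R)-3,7-dimethyloct-6-enoyl]oxazolidin-2-one | O=C1OC[C@H](Cc2ccccc2)N1C(=O)C[C@H](C)CCC=C(C)C | intermediate
32 | (S)-4-benzyl-3-[(2R,3R)-2-[(benzyloxy)methyl]-3,7-dimethyloct-6-enoyl]oxazolidin-2-one | O=C1OC[C@H](Cc2ccccc2)N1C(=O)[C@@H](COCc1ccccc1)[C@H](C)CCC=C(C)C | intermediate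
33 | (2R,3R)-2-[(benzyloxy)methyl]-3,7-dimethyloct-6-enoic acid | OC(=O)[C@@H](COCc1ccccc1)[C@H](C)CCC=C(C)C | intermediate
34 | (2R,3R)-2-[(benzyloxy)methyl]-3,7-dimethyloct-6-enoyl chloride | ClC(=O)[C@@H](COCc1ccccc1)[C@H](C)CCC=C(C)C | intermediate
35 | (3R,4R)-3-[(benzyloxy)methyl]-1-(1,3-dioxolan-2-yl)-4,8-dimethylnon-7-en-2-one | O=C(CC1OCCO1)[C@@H](COCc1ccccc1)[C@H](C)CCC=C(C)C | intermediate
36 | (2R,3R,4R)-3-[(benzyloxy)methyl]-1-(1,3-dioxolan-2-yl)-2,4,8-trimethylnon-7-en-2-ol | C[C@@](O)(CC1OCCO1)[C@@H](COCc1ccccc1)[C@H](C)CCC=C(C)C | intermediate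
37 | (4R,5R,6R)-5-[(benzyloxy)methyl]-7-(1,3-dioxolan-2-yl)-6-hydroxy-4,6-dimethylheptanal | C[C@@](O)(CC1OCCO1)[C@@H](COCc1ccccc1)[C@H](C)CCC=O | intermediate
38 | (4R,5R,6R)-5-[(benzyloxy)methyl]-7-(1,3-dioxolan-2-yl)-4,6-dimethylheptane-1,6-diol | C[C@@](O)(CC1OCCO1)[C@@H](COCc1ccccc1)[C@H](C)CCCO | intermediate
39 | (4R,5R,6R)-5-[(benzyloxy)methyl]-7-(1,3-dioxolan-2-yl)-6-hydroxy-4,6-dimethylheptyl acetate | C[C@@](O)(CC1OCCO1)[C@@H](COCc1ccccc1)[C@H](C)CCCOC(C)=O | intermediate
40 | (4R,5R,6R)-7-(1,3-dioxolan-2-yl)-6-hydroxy-5-(hydroxymethyl)-4,6-dimethylheptyl acetate | C[C@@](O)(CC1OCCO1)[C@@H](CO)[C@H](C)CCCOC(C)=O | intermediate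
41 | (4R,5S,6R)-7-(1,3-dioxolan-2-yl)-6-hydroxy-4,6-dimethyl-5-{[(1-phenyl-1H-tetrazol-5-yl)sulfanyl]methyl}heptyl acetate | C[C@@](O)(CC1OCCO1)[C@@H](CSc1nnnn1-c1ccccc1)[C@H](C)CCCOC(C)=O | intermediate
42 | (4R,5S,6R)-7-(1,3-dioxolan-2-yl)-6-hydroxy-4,6-dimethyl-5-{[(1-phenyl-1H-tetrazol-5-yl)sulfonyl]methyl}heptyl acetate | C[C@@](O)(CC1OCCO1)[C@@H](CS(=O)(=O)c1nnnn1-c1ccccc1)[C@H](C)CCCOC(C)=O | intermediate
43 | triethylsilyl ether of 42 at the tertiary C18 oxygen | C[C@@](O[Si](CC)(CC)CC)(CC1OCCO1)[C@@H](CS(=O)(=O)c1nnnn1-c1ccccc1)[C@H](C)CCCOC(C)=O | intermediate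
44 | coupled (E)-C31=C32 alkene: C13 CH2OTBS, C18 OTES, C16 dioxolane, amine-masked lactone | CN(C)C[C@@H]1C(=O)O[C@@H]2C[C@@H](C)[C@]34C[C@@](CO[Si](C)(C)C(C)(C)C)(/C=C/[C@@H]([C@H](C)CCCOC(C)=O)[C@](C)(O[Si](CC)(CC)CC)CC5OCCO5)[C@H](C(C)=C3C[C@@H]12)[C@H]4OC(C)=O | intermediate
45 | diol from 44 (C13 CH2OH, C18 OH) | CN(C)C[C@@H]1C(=O)O[C@@H]2C[C@@H](C)[C@]34C[C@@](CO)(/C=C/[C@@H]([C@H](C)CCCOC(C)=O)[C@](C)(O)CC5OCCO5)[C@H](C(C)=C3C[C@@H]12)[C@H]4OC(C)=O | intermediate
46 | C13 aldehyde from 45 | CN(C)C[C@@H]1C(=O)O[C@@H]2C[C@@H](C)[C@]34C[C@@](C=O)(/C=C/[C@@H]([C@H](C)CCCOC(C)=O)[C@](C)(O)CC5OCCO5)[C@H](C(C)=C3C[C@@H]12)[C@H]4OC(C)=O | intermediate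
47 | C13 carboxylic acid from 46 | CN(C)C[C@@H]1C(=O)O[C@@H]2C[C@@H](C)[C@]34C[C@@](C(=O)O)(/C=C/[C@@H]([C@H](C)CCCOC(C)=O)[C@](C)(O)CC5OCCO5)[C@H](C(C)=C3C[C@@H]12)[C@H]4OC(C)=O | intermediate
48 | trimethylammonium iodide of the C13 methyl ester | C[N+](C)(C)C[C@@H]1C(=O)O[C@@H]2C[C@@H](C)[C@]34C[C@@](C(=O)OC)(/C=C/[C@@H]([C@H](C)CCCOC(C)=O)[C@](C)(O)CC5OCCO5)[C@H](C(C)=C3C[C@@H]12)[C@H]4OC(C)=O.[I-] | intermediate
49 | C13 methyl ester with free α-methylene lactone and C16 dioxolane | C=C1C(=O)O[C@@H]2C[C@@H](C)[C@]34C[C@@](C(=O)OC)(/C=C/[C@@H]([C@H](C)CCCOC(C)=O)[C@](C)(O)CC5OCCO5)[C@H](C(C)=C3C[C@@H]12)[C@H]4OC(C)=O | intermediate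
50 | β-hydroxy aldehyde with (E)-alkenyl group on C12 (ene precursor) | C=C1C(=O)O[C@@H]2C[C@@H](C)[C@]34C[C@@](C(=O)OC)(/C=C/[C@@H]([C@H](C)CCCOC(C)=O)[C@](C)(O)CC=O)[C@H](C(C)=C3C[C@@H]12)[C@H]4OC(C)=O | intermediate
51 | cyclohexenediol methyl ester (seco lower lactone) | C=C1C(=O)O[C@@H]2C[C@@H](C)[C@]34C[C@@](C(=O)OC)([C@@H]5C=C([C@H](C)CCCOC(C)=O)[C@](C)(O)C[C@@H]5O)[C@H](C(C)=C3C[C@@H]12)[C@H]4OC(C)=O | intermediate
52 | CNP0257312.1 | C=C1C(=O)O[C@@H]2C[C@@H](C)[C@]34C[C@]5(C(=O)O[C@H]6C[C@@](C)(O)C([C@H](C)CCCOC(C)=O)=C[C@H]65)[C@H](C(C)=C3C[C@@H]12)[C@H]4OC(C)=O | target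

**Step count and risk**

Total: 39 steps. Longest linear sequence: 26 steps (steps 1–17, 20, 32–39). The sulfone arm takes 11 steps (21–31) and the dienophile 2 (18–19).

Least certain steps:

Step 38 (key step). The developing C31 cation may be intercepted by chloride or a 1,2-shift (Prins manifold) instead of losing the C21 proton. The boat-like array may also fail to form, because the quaternary C12 next to the reacting alkene carries an electron-withdrawing ester. Fallback: run the ring closure with C13 at the alcohol level, where the neighbour is a small electron-rich CH2O–Al group, and make the lactone by oxidation. It sets out from 45. MeI/K2CO3 in DMF releases the methylene lactone and gives diol acetal F1. TsOH in wet acetone gives hydroxy aldehyde F2. Me2AlCl (3.3 equiv) closes the ring to triol F3. TEMPO with PhI(OAc)2 then oxidises only the primary C13 alcohol, and the lactol formed with O15 is oxidised on to the lactone, which returns to the route at 52.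

Step 20. Orientational control at C12 may be incomplete, because the formyl and silyloxymethyl groups differ little in size, so part of the adduct may carry the formyl group endo. A slow cycloaddition would also let diene 26 drain away by [1,5]-hydrogen shift. Fallback: interchange the functional groups on the C12 epimer instead of relying on a selective cycloaddition. It sets out from the endo-formyl adduct F4 (from 21 and 24). Pinnick oxidation gives acid F5 and TMSCHN2 gives methyl ester F6, so the endo carbon is already the C13 ester. HF·pyridine gives alcohol F7 and Dess–Martin oxidation gives the exo aldehyde F8. Olefination with 43 under the conditions of step 32 gives alkene F9, and MeI/K2CO3 gives methylene lactone F10. The acid of step 37 removes dioxolane and TES ether and returns to the route at 50, so both C12 epimers converge and steps 33–35 are not needed for this material.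

Step 32. The hindered sulfonyl anion may add too slowly to the neopentyl aldehyde, so that attack of base on the acetates and self-condensation of the sulfone take over. Fallback: reverse the polarity of the olefination. From 27, NaBH4 gives neopentyl alcohol F11. Mitsunobu reaction with 1-phenyl-1H-tetrazole-5-thiol (PBu3, azodicarboxamide, 60 °C) gives sulfide F12, and molybdate/H2O2 with one equivalent of TsOH (amine protonated) gives sulfone F13. From 39, TESOTf gives silyl ether F14, hydrogenolysis gives alcohol F15 and Dess–Martin oxidation gives the less hindered α-branched aldehyde F16. The potassium anion of F13 and F16 then give the same alkene and return to the route at 44.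

Step 16. Catalyst control may be eroded by the α′-selenide, whose configuration differs in the two C34 series (one matched, one mismatched), giving poor facial selectivity at C39. Fallback: give up catalyst control and invert instead. Reduction of 19 with NaBH4/CeCl3 and separation give 20 and its C39 epimer, alcohol F17. F17 is converted by Mitsunobu reaction with acetic acid (SN2 at the carbinol; SN2′ is blocked by the tetrasubstituted alkene) into the acetate with inverted C39, while 20 is acetylated as in step 17; both return to the route at 21.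

**Further compounds**

F1 | step 38 | methylene lactone diol with C16 dioxolane (C13 CH2OH) | C=C1C(=O)O[C@@H]2C[C@@H](C)[C@]34C[C@@](CO)(/C=C/[C@@H]([C@H](C)CCCOC(C)=O)[C@](C)(O)CC5OCCO5)[C@H](C(C)=C3C[C@@H]12)[C@H]4OC(C)=O
F2 | step 38 | β-hydroxy aldehyde with C13 CH2OH | C=C1C(=O)O[C@@H]2C[C@@H](C)[C@]34C[C@@](CO)(/C=C/[C@@H]([C@H](C)CCCOC(C)=O)[C@](C)(O)CC=O)[C@H](C(C)=C3C[C@@H]12)[C@H]4OC(C)=O
F3 | step 38 | cyclohexene triol (C13 CH2OH, C16 OH, C18 OH) | C=C1C(=O)O[C@@H]2C[C@@H](C)[C@]34C[C@@](CO)([C@@H]5C=C([C@H](C)CCCOC(C)=O)[C@](C)(O)C[C@@H]5O)[C@H](C(C)=C3C[C@@H]12)[C@H]4OC(C)=O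
F4 | step 20 | C12 epimer of 27 (formyl endo, silyloxymethyl exo) | CN(C)C[C@@H]1C(=O)O[C@@H]2C[C@@H](C)[C@]34C[C@@](C=O)(CO[Si](C)(C)C(C)(C)C)[C@H](C(C)=C3C[C@@H]12)[C@H]4OC(C)=O
F5 | step 20 | endo carboxylic acid from F4 | CN(C)C[C@@H]1C(=O)O[C@@H]2C[C@@H](C)[C@]34C[C@@](C(=O)O)(CO[Si](C)(C)C(C)(C)C)[C@H](C(C)=C3C[C@@H]12)[C@H]4OC(C)=O
F6 | step 20 | endo methyl ester with exo CH2OTBS | CN(C)C[C@@H]1C(=O)O[C@@H]2C[C@@H](C)[C@]34C[C@@](C(=O)OC)(CO[Si](C)(C)C(C)(C)C)[C@H](C(C)=C3C[C@@H]12)[C@H]4OC(C)=O
F7 | step 20 | endo methyl ester with exo CH2OH | CN(C)C[C@@H]1C(=O)O[C@@H]2C[C@@H](C)[C@]34C[C@@](C(=O)OC)(CO)[C@H](C(C)=C3C[C@@H]12)[C@H]4OC(C)=O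
F8 | step 20 | endo methyl ester with exo formyl group | CN(C)C[C@@H]1C(=O)O[C@@H]2C[C@@H](C)[C@]34C[C@@](C(=O)OC)(C=O)[C@H](C(C)=C3C[C@@H]12)[C@H]4OC(C)=O
F9 | step 20 | coupled (E)-alkene with C13 ester, C18 OTES, dioxolane, amine-masked lactone | CN(C)C[C@@H]1C(=O)O[C@@H]2C[C@@H](C)[C@]34C[C@@](C(=O)OC)(/C=C/[C@@H]([C@H](C)CCCOC(C)=O)[C@](C)(O[Si](CC)(CC)CC)CC5OCCO5)[C@H](C(C)=C3C[C@@H]12)[C@H]4OC(C)=O
F10 | step 20 | C18 triethylsilyl ether of 49 | C=C1C(=O)O[C@@H]2C[C@@H](C)[C@]34C[C@@](C(=O)OC)(/C=C/[C@@H]([C@H](C)CCCOC(C)=O)[C@](C)(O[Si](CC)(CC)CC)CC5OCCO5)[C@H](C(C)=C3C[C@@H]12)[C@H]4OC(C)=O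
F11 | step 32 | exo hydroxymethyl norbornene from 27 | CN(C)C[C@@H]1C(=O)O[C@@H]2C[C@@H](C)[C@]34C[C@](CO)(CO[Si](C)(C)C(C)(C)C)[C@H](C(C)=C3C[C@@H]12)[C@H]4OC(C)=O
F12 | step 32 | exo (1-phenyltetrazol-5-yl)sulfanylmethyl norbornene | CN(C)C[C@@H]1C(=O)O[C@@H]2C[C@@H](C)[C@]34C[C@](CSc5nnnn5-c5ccccc5)(CO[Si](C)(C)C(C)(C)C)[C@H](C(C)=C3C[C@@H]12)[C@H]4OC(C)=O
F13 | step 32 | exo (1-phenyltetrazol-5-yl)sulfonylmethyl norbornene | CN(C)C[C@@H]1C(=O)O[C@@H]2C[C@@H](C)[C@]34C[C@](CS(=O)(=O)c5nnnn5-c5ccccc5)(CO[Si](C)(C)C(C)(C)C)[C@H](C(C)=C3C[C@@H]12)[C@H]4OC(C)=O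
F14 | step 32 | C18 triethylsilyl ether of 39 | C[C@@](O[Si](CC)(CC)CC)(CC1OCCO1)[C@@H](COCc1ccccc1)[C@H](C)CCCOC(C)=O
F15 | step 32 | C31 alcohol with C18 OTES | C[C@@](O[Si](CC)(CC)CC)(CC1OCCO1)[C@@H](CO)[C@H](C)CCCOC(C)=O
F16 | step 32 | C31 aldehyde with C18 OTES | C[C@@](O[Si](CC)(CC)CC)(CC1OCCO1)[C@@H](C=O)[C@H](C)CCCOC(C)=O
F17 | step 16 | C39 epimer of 20 | CN(C)C[C@@H]1C(=O)O[C@@H]2C[C@@H](C)C3=C(C[C@@H]12)C(C)C([Se]c1ccccc1)[C@@H]3O
A1 | alternative 1 | bicyclo[5.3.0]decenone ketal with C8 methyl and C38 acetate side chain | O=C1C[C@@H](C)C2=C(C[C@H]1CC(=O)OC)[C@@H](C)CC23OCCO3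
A2 | alternative 2 | endo norbornene carboxylic acid with silyl-protected lower ring | C1C(=O)O[C@@H]2C[C@@H](C)[C@]34C[C@@](C(=O)O)([C@@H]5C=C([C@H](C)CCCO[Si](C)(C)C(C)(C)C)[C@](C)(O[Si](C)(C)C)C[C@@H]5O[Si](CC)(CC)CC)[C@H](C(C)=C3C[C@@H]12)[C@H]4O[Si](C)(C)C(C)(C)C
A3 | alternative 3 | seven-membered hydroxy α-methylene ester | C=C(C(=O)OC)[C@H]1[C@H](O)C[C@@H](C)[C@]34C[C@]5(C(=O)O[C@H]6C[C@@](C)(O)C([C@H](C)CCCOC(C)=O)=C[C@H]65)[C@H](C(C)=C3C1)[C@H]4OC(C)=O
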